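The constants used here are those of an exercise; the rest is arithmetic.

**The vessel.** A closed, stirred vessel at constant temperature starts with substrate as its charge, and each unit charged then stands in one of five forms, a homo dimer counted as two.

substrate 0.80 M; time 1.5 h

    substrate ⇌ target (K1 = 3.2, k1 = 1.49 × 10⁻⁴ s⁻¹)
    substrate ⇌ isomer of the product (K2 = 1.29, k2 = 1.85 × 10⁻⁴ s⁻¹)
    substrate ⇌ dormant form (K3 = 0.641, k3 = 2.59 × 10⁻⁴ s⁻¹)
    2 substrate → homo dimer (k4 = 1.09 × 10⁻⁴ M⁻¹ s⁻¹)

- a species is counted by the substrate in it: one homo dimer counts as two
- two of one species on the left: rate k times its square, two consumed each time
- run time (flask): 1.5 h

- how much target there is at 1.5 h, in percent of the substrate charged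
- how much isomer of the product there is at 1.5 h, in percent of the substrate charged

**Turning ratio.** Write the balance of the isomer of the product: its net rate is k2 times (substrate minus isomer/K2). It therefore gains while isomer over substrate stands below K2 and loses above it. Call this the turning ratio, 1.29.

**The ladder.** Substrate leaves at a summed starting rate of 2.21 M h⁻¹, which if taken as first order gives a starting half-life of 0.251 h, and on this rung it feeds the four paths in their starting shares. Next, dormant form relaxes against substrate with a half-life of 0.290 h, faster than the isomer pair at 0.586 h, so it should begin handing material back first. On the top rung stand the half-life of substrate by the forward step to target alone, 1.3 h, and its first half-life by the step to homo dimer alone, 1.59 h, both slower than the isomer pair, so I expect target and homo dimer to be still collecting at 1.5 h.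

**My reckoning.** The run lasts 5.98 first-rung half-lives and 2.56 isomer ones, so as a rough step I count the substrate as used up and the isomer as near its turn, where it neither gains nor loses. Its starting share, the selectivity, then gives 24.1% isomer. For target I expect more than its starting share, 19.4%, as what dormant form and isomer return passes through substrate again; this is an estimate, not a proven bound.

**The forecast.** The forecast puts target at 25.4%, above that starting share, and isomer at 23%, under my figure, calling the isomer “already close to quasi-equilibrium with the substrate”.

**The result.** The simulation gives 25.2% target and 23.0% isomer, with 19.7% substrate left at 1.50 h. Isomer over substrate is then 1.17, below the turning ratio, so by the rule you are still on the gaining side. The neighbouring flask, read at 2.5 h, stands on the losing side: its 22.9% isomer on 16.4% substrate is a ratio of 1.40, above the turning ratio of 1.29.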